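**Retrosynthetic overview**

1. Numbering: ring C1 (bears CO2Me), C2 (=CH), C3, C4 (stereocentre), C5 … C14; side chain C15(Me)=C16–C17–C18=C19Me2 on C4.
2. The only ring, the 14-membered carbocycle C1–C14, is closed last, at C1(sp2)–C14(sp3), by a one-pot diene hydroboration/B-alkyl Suzuki–Miyaura macrocyclization of an acyclic (Z)-α-chloroenoate; this step gives the target itself.
3. Enabling feature: C1 is the α-carbon of the ring (E)-enoate C1=C2 (ring carbons C14 and C3 cis), and C14–C13 is homoallylic to the ring olefin C11=C12. C14 can therefore enter as the terminus of a C14=C13–C12=C11 diene and C1 as a stereodefined alkenyl chloride.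
4. C1 and its ester come from Cr(II) olefination of a C2 aldehyde with methyl trichloroacetate; C2–C3, the C4 stereocentre and the (E)-C15=C16 olefin come from one Johnson–Claisen rearrangement of an (R)-C16 allylic alcohol (CBS reduction).
5. The C13–C16 backbone with both ring (E)-olefins is (2E,6E)-farnesol, opened at C16 by SeO2 allylic oxidation and α-prenylated.

Key step: step 13

Remark: the structure is read as (R) at C4 with all four trisubstituted C=C bonds (E) (in the ring enoate the ester is trans to C3); farnesol is used as the pure (2E,6E) isomer.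

**Route**

Step 1
Reactants: 1 (2E,6E)-farnesol
Product: 2 tert-butyldimethylsilyl ether of (2E,6E)-farnesol
Conditions: TBSCl, imidazole, DMF, 0 °C to rt
Reagents that add atoms: tert-butyldimethylsilyl chloride, CC(C)(C)[Si](C)(C)Cl
Why: Standard silyl ether protection of the primary allylic alcohol, so that the C13 oxygen survives the organobarium, borane and Claisen steps.

Step 2
Reactants: 2 tert-butyldimethylsilyl ether of (2E,6E)-farnesol
Product: 3 (2E,6E,10E)-12-(tert-butyldimethylsilyloxy)-2,6,10-trimethyldodeca-2,6,10-trien-1-ol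
Conditions: SeO2 (cat.), t-BuOOH, salicylic acid (cat.), CH2Cl2, 0 °C to rt
Reagents that add atoms: tert-butyl hydroperoxide, CC(C)(C)OO
Why: SeO2/t-BuOOH allylic oxidation (ene reaction then [2,3]-sigmatropic shift) is established on farnesyl derivatives to hydroxylate the (E)-methyl group of the terminal trisubstituted olefin, giving the (E)-allylic alcohol at C16.

Step 3
Reactants: 3 (2E,6E,10E)-12-(tert-butyldimethylsilyloxy)-2,6,10-trimethyldodeca-2,6,10-trien-1-ol
Product: 4 (2E,6E,10E)-12-(tert-butyldimethylsilyloxy)-2,6,10-trimethyldodeca-2,6,10-trienal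
Conditions: MnO2, CH2Cl2, rt
Reagents that add atoms: none
Why: MnO2 oxidation is selective for allylic alcohols and should give the (E)-enal without isomerization.

Step 4
Reactants: 4 (2E,6E,10E)-12-(tert-butyldimethylsilyloxy)-2,6,10-trimethyldodeca-2,6,10-trienal; 5 prenyl chloride (1-chloro-3-methylbut-2-ene)
Product: 6 rac-(6E,10E,14E)-16-(tert-butyldimethylsilyloxy)-2,6,10,14-tetramethylhexadeca-2,6,10,14-tetraen-5-ol
Conditions: BaI2, lithium biphenylide, THF, rt; 5, −78 °C; then 4, −78 °C; aq. NH4Cl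
Reagents that add atoms: prenyl chloride (5), CC(C)=CCCl
Why: Carbonyl allylation with an allylic barium reagent proceeds 1,2 and through the α-carbon of the allyl unit, so the prenyl CH2 (C17) and not the tertiary carbon bonds to C16; the carbinol centre forms racemic and is erased in step 5.

Step 5
Reactants: 6 rac-(6E,10E,14E)-16-(tert-butyldimethylsilyloxy)-2,6,10,14-tetramethylhexadeca-2,6,10,14-tetraen-5-ol
Product: 7 (6E,10E,14E)-16-(tert-butyldimethylsilyloxy)-2,6,10,14-tetramethylhexadeca-2,6,10,14-tetraen-5-one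
Conditions: MnO2, CH2Cl2, rt
Reagents that add atoms: none
Why: Allylic oxidation with MnO2 under neutral conditions gives the enone and should not move the β,γ-olefin C18=C19 into conjugation.

Step 6
Reactants: 7 (6E,10E,14E)-16-(tert-butyldimethylsilyloxy)-2,6,10,14-tetramethylhexadeca-2,6,10,14-tetraen-5-one
Product: 8 (5R,6E,10E,14E)-16-(tert-butyldimethylsilyloxy)-2,6,10,14-tetramethylhexadeca-2,6,10,14-tetraen-5-ol
Conditions: (S)-2-methyl-CBS-oxazaborolidine (cat.), catecholborane, toluene, −78 °C; aq. NaOH work-up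
Reagents that add atoms: none
Why: Corey–Bakshi–Shibata reduction with the alkenyl group as the large and the CH2 group as the small ketone substituent should give the (R)-carbinol at C16 with the (S)-catalyst (same sense as acetophenone to (R)-1-phenylethanol), and catecholborane at −78 °C reduces 1,2 without hydroborating the olefins.

Step 7
Reactants: 8 (5R,6E,10E,14E)-16-(tert-butyldimethylsilyloxy)-2,6,10,14-tetramethylhexadeca-2,6,10,14-tetraen-5-ol; 9 triethyl orthoacetate
Product: 11 ethyl (3R,4E)-3-[(3E,7E)-9-(tert-butyldimethylsilyloxy)-3,7-dimethylnona-3,7-dien-1-yl]-4,8-dimethylnona-4,7-dienoate, via ketene acetal 10 (not isolated)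
Conditions: 9 (excess), EtCO2H (cat.), 135 °C, removal of EtOH
Reagents that add atoms: triethyl orthoacetate (9), CCOC(C)(OCC)OCC
Why: Johnson orthoester Claisen rearrangement through a chair transition state with the C17 chain equatorial forms the (E)-C15=C16 olefin and transfers the C16 (R) C–O chirality suprafacially to the new C3–C4 bond, which sets C4 as (R).

Step 8
Reactants: 11 ethyl (3R,4E)-3-[(3E,7E)-9-(tert-butyldimethylsilyloxy)-3,7-dimethylnona-3,7-dien-1-yl]-4,8-dimethylnona-4,7-dienoate
Product: 12 ethyl (3R,4E)-3-[(3E,7E)-9-hydroxy-3,7-dimethylnona-3,7-dien-1-yl]-4,8-dimethylnona-4,7-dienoate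
Conditions: HF·pyridine, pyridine, THF, 0 °C to rt
Reagents that add atoms: none
Why: Buffered fluoride cleavage of the silyl ether frees the C13 allylic alcohol without touching the ester or the skipped diene.

Step 9
Reactants: 12 ethyl (3R,4E)-3-[(3E,7E)-9-hydroxy-3,7-dimethylnona-3,7-dien-1-yl]-4,8-dimethylnona-4,7-dienoate
Product: 13 ethyl (3R,4E)-3-[(3E,7E)-3,7-dimethyl-9-oxonona-3,7-dien-1-yl]-4,8-dimethylnona-4,7-dienoate
Conditions: MnO2, CH2Cl2, rt
Reagents that add atoms: none
Why: MnO2 allylic oxidation as in step 3; the saturated ester and the non-allylic positions are inert.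

Step 10
Reactants: 13 ethyl (3R,4E)-3-[(3E,7E)-3,7-dimethyl-9-oxonona-3,7-dien-1-yl]-4,8-dimethylnona-4,7-dienoate; 14 methyltriphenylphosphonium bromide
Product: 15 ethyl (3R,4E)-3-[(3E,7E)-3,7-dimethyldeca-3,7,9-trien-1-yl]-4,8-dimethylnona-4,7-dienoate
Conditions: 14, KOt-Bu, THF, 0 °C; then 13, −78 to 0 °C
Reagents that add atoms: methyltriphenylphosphonium bromide (14), C[P+](c1ccccc1)(c1ccccc1)c1ccccc1.[Br-]
Why: Wittig methylenation of the enal with the preformed non-stabilized ylide gives the terminal (E)-1,3-diene; the ethyl ester does not react at low temperature and C4 is not acidic.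

Step 11
Reactants: 15 ethyl (3R,4E)-3-[(3E,7E)-3,7-dimethyldeca-3,7,9-trien-1-yl]-4,8-dimethylnona-4,7-dienoate
Product: 16 (3R,4E)-3-[(3E,7E)-3,7-dimethyldeca-3,7,9-trien-1-yl]-4,8-dimethylnona-4,7-dienal
Conditions: DIBAL-H, CH2Cl2, −78 °C; Rochelle salt
Reagents that add atoms: none
Why: Partial ester reduction with DIBAL-H at −78 °C stops at the aluminium hemiacetal, which gives the aldehyde on work-up; the β-stereocentre C4 cannot epimerize.

Step 12
Reactants: 16 (3R,4E)-3-[(3E,7E)-3,7-dimethyldeca-3,7,9-trien-1-yl]-4,8-dimethylnona-4,7-dienal; 17 methyl trichloroacetate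
Product: 18 methyl (2Z,5R,6E)-2-chloro-5-[(3E,7E)-3,7-dimethyldeca-3,7,9-trien-1-yl]-6,10-dimethylundeca-2,6,9-trienoate
Conditions: CrCl2, 17, THF, rt
Reagents that add atoms: methyl trichloroacetate (17), COC(=O)C(Cl)(Cl)Cl
Why: Cr(II)-mediated olefination of an aldehyde with a trihaloacetate (Reformatsky-type addition of the chromium dichloroenolate, then reductive anti-elimination) gives the (Z)-α-chloroacrylate with the ester trans to C3, under neutral conditions that tolerate the diene and the β-stereocentre.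

Step 13
Reactants: 18 methyl (2Z,5R,6E)-2-chloro-5-[(3E,7E)-3,7-dimethyldeca-3,7,9-trien-1-yl]-6,10-dimethylundeca-2,6,9-trienoate; 19 9-borabicyclo[3.3.1]nonane (9-BBN-H)
Product: 21 methyl (1E,4R,7E,11E)-7,11-dimethyl-4-[(2E)-6-methylhepta-2,5-dien-2-yl]cyclotetradeca-1,7,11-triene-1-carboxylate (target), via alkylborane 20 (not isolated)
Conditions: 19, THF, 0 °C to rt; then slow addition to Pd(OAc)2 (cat.), SPhos (cat.), K3PO4, THF/H2O, 40 °C, ca. 1 mM
Reagents that add atoms: none
Why: 9-BBN adds to the only monosubstituted C=C, the C14=C13 terminus of the diene, and places boron on C14 (the trisubstituted olefins, the electron-poor chloroalkene and the ester react far more slowly); Pd(0) then inserts into the C1–Cl bond, the base-activated borane transfers C14 to palladium, and reductive elimination forms C1–C14. The closest known reaction type is the B-alkyl Suzuki–Miyaura coupling used for sp3–sp2 macrocyclization, here with an α-haloacrylate as the electrophile. The 14-membered ring closes end to end through a 15-membered palladacycle that contracts on reductive elimination, so no small-ring geometric constraint applies. No stereocentre is created: the (E)-geometry of the ring enoate C1=C2 follows from retention at the (Z)-chloroalkene carbon, and C4 is untouched. The step needs chemoselective hydroboration (secured by 9-BBN and the single terminal vinyl group), cyclization over oligomerization (slow addition, high dilution), and transmetalation faster than Heck insertion of the alkenylpalladium into C15=C16 or β-hydride loss (electron-rich biarylphosphine, mild temperature, hindered trisubstituted olefin).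

**Compound list**

1 | (2E,6E)-farnesol | OC/C=C(C)/CC/C=C(C)/CCC=C(C)C | starting material
2 | tert-butyldimethylsilyl ether of (2E,6E)-farnesol | CC(C)(C)[Si](C)(C)OC/C=C(C)/CC/C=C(C)/CCC=C(C)C | intermediate
3 | (2E,6E,10E)-12-(tert-butyldimethylsilyloxy)-2,6,10-trimethyldodeca-2,6,10-trien-1-ol | CC(C)(C)[Si](C)(C)OC/C=C(C)/CC/C=C(C)/CC/C=C(C)/CO | intermediate
4 | (2E,6E,10E)-12-(tert-butyldimethylsilyloxy)-2,6,10-trimethyldodeca-2,6,10-trienal | CC(C)(C)[Si](C)(C)OC/C=C(C)/CC/C=C(C)/CC/C=C(C)/C=O | intermediate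
5 | prenyl chloride (1-chloro-3-methylbut-2-ene) | CC(C)=CCCl | starting material
6 | rac-(6E,10E,14E)-16-(tert-butyldimethylsilyloxy)-2,6,10,14-tetramethylhexadeca-2,6,10,14-tetraen-5-ol | CC(C)(C)[Si](C)(C)OC/C=C(C)/CC/C=C(C)/CC/C=C(C)/C(O)CC=C(C)C | intermediate
7 | (6E,10E,14E)-16-(tert-butyldimethylsilyloxy)-2,6,10,14-tetramethylhexadeca-2,6,10,14-tetraen-5-one | CC(C)(C)[Si](C)(C)OC/C=C(C)/CC/C=C(C)/CC/C=C(C)/C(=O)CC=C(C)C | intermediate
8 | (5R,6E,10E,14E)-16-(tert-butyldimethylsilyloxy)-2,6,10,14-tetramethylhexadeca-2,6,10,14-tetraen-5-ol | CC(C)(C)[Si](C)(C)OC/C=C(C)/CC/C=C(C)/CC/C=C(C)/[C@H](O)CC=C(C)C | intermediate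
9 | triethyl orthoacetate | CCOC(C)(OCC)OCC | starting material
10 | ketene acetal: 1-ethoxyvinyl ether of alcohol 8 (carbinol carbon still R) | CC(C)(C)[Si](C)(C)OC/C=C(C)/CC/C=C(C)/CC/C=C(C)/[C@H](OC(=C)OCC)CC=C(C)C | intermediate
11 | ethyl (3R,4E)-3-[(3E,7E)-9-(tert-butyldimethylsilyloxy)-3,7-dimethylnona-3,7-dien-1-yl]-4,8-dimethylnona-4,7-dienoate | CC(C)(C)[Si](C)(C)OC/C=C(C)/CC/C=C(C)/CC[C@H](CC(=O)OCC)/C(C)=C/CC=C(C)C | intermediate
12 | ethyl (3R,4E)-3-[(3E,7E)-9-hydroxy-3,7-dimethylnona-3,7-dien-1-yl]-4,8-dimethylnona-4,7-dienoate | OC/C=C(C)/CC/C=C(C)/CC[C@H](CC(=O)OCC)/C(C)=C/CC=C(C)C | intermediate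
13 | ethyl (3R,4E)-3-[(3E,7E)-3,7-dimethyl-9-oxonona-3,7-dien-1-yl]-4,8-dimethylnona-4,7-dienoate | O=C/C=C(C)/CC/C=C(C)/CC[C@H](CC(=O)OCC)/C(C)=C/CC=C(C)C | intermediate
14 | methyltriphenylphosphonium bromide | C[P+](c1ccccc1)(c1ccccc1)c1ccccc1.[Br-] | starting material
15 | ethyl (3R,4E)-3-[(3E,7E)-3,7-dimethyldeca-3,7,9-trien-1-yl]-4,8-dimethylnona-4,7-dienoate | C=C/C=C(C)/CC/C=C(C)/CC[C@H](CC(=O)OCC)/C(C)=C/CC=C(C)C | intermediate
16 | (3R,4E)-3-[(3E,7E)-3,7-dimethyldeca-3,7,9-trien-1-yl]-4,8-dimethylnona-4,7-dienal | C=C/C=C(C)/CC/C=C(C)/CC[C@H](CC=O)/C(C)=C/CC=C(C)C | intermediate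
17 | methyl trichloroacetate | COC(=O)C(Cl)(Cl)Cl | starting material
18 | methyl (2Z,5R,6E)-2-chloro-5-[(3E,7E)-3,7-dimethyldeca-3,7,9-trien-1-yl]-6,10-dimethylundeca-2,6,9-trienoate | COC(=O)/C(Cl)=C/C[C@H](/C(C)=C/CC=C(C)C)CC/C(C)=C/CC/C(C)=C/C=C | intermediate
19 | 9-borabicyclo[3.3.1]nonane (9-BBN-H) | B1C2CCCC1CCC2 | starting material
20 | alkylborane: methyl (2Z,5R,6E)-5-[(3E,7E)-10-(9-borabicyclo[3.3.1]nonan-9-yl)-3,7-dimethyldeca-3,7-dien-1-yl]-2-chloro-6,10-dimethylundeca-2,6,9-trienoate | COC(=O)/C(Cl)=C/C[C@H](/C(C)=C/CC=C(C)C)CC/C(C)=C/CC/C(C)=C/CCB1C2CCCC1CCC2 | intermediate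
21 | methyl (1E,4R,7E,11E)-7,11-dimethyl-4-[(2E)-6-methylhepta-2,5-dien-2-yl]cyclotetradeca-1,7,11-triene-1-carboxylate | COC(=O)/C1=C/C[C@H](/C(C)=C/CC=C(C)C)CC/C(C)=C/CC/C(C)=C/CC1 | target

**Count and risks**

Total step count: 13. Longest linear sequence: 13 steps (1 to 21).

Steps most likely to fail:

1. Step 13 (macrocyclization). Intermolecular coupling may outrun the 14-membered ring closure; slow oxidative addition into the alkenyl chloride may leave time for protodeboronation or β-hydride loss; the alkenylpalladium may insert into the C15=C16 olefin instead of transmetalating. The fallback closes the ring at C1=C2 by Horner–Wadsworth–Emmons olefination; it sets out from aldehyde 16 and returns at target 21. Aldehyde 16 is protected (HC(OMe)3, PPTS, MeOH) as the dimethyl acetal F1. 9-BBN hydroboration of the diene terminus gives the alkylborane F2, and NaOH/H2O2 gives the primary C14 alcohol F3. Iodination (I2, PPh3, imidazole) gives the primary iodide F4. Alkylation of the sodium salt of trimethyl phosphonoacetate (NaH, DMF) gives the α-alkylated phosphonoacetate F5. Acetal hydrolysis (PPTS, acetone/H2O) gives the phosphonate aldehyde F6, which is cyclized with LiCl and DBU in MeCN at high dilution to 21; the stabilized phosphonate should favour the (E)-enoate.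

2. Step 4 (α-prenylation). The allyl unit may react through its tertiary γ-carbon, or the active barium may form incompletely, so that the reverse-prenyl isomer or unreacted enal results. The fallback uses a sulfone-stabilized allyl anion, which reacts at its α-carbon; it sets out from enal 4 and returns at enone 7 (steps 4 and 5 replaced). Lithiated 3-methylbut-2-enyl phenyl sulfone (n-BuLi, THF, −78 °C) adds to 4 to give the β-hydroxy sulfone F7. Dess–Martin oxidation gives the β-keto sulfone F8, and reductive desulfonylation (aluminium amalgam, aq. THF) gives 7.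

3. Step 2 (allylic oxidation). Oxidation may spread over the other allylic positions or run on to the enal and acid, and conversion may stay low. The fallback replaces C–H oxidation by terminal olefin cleavage and re-olefination; it sets out from silyl ether 2 and returns at enal 4 (steps 2 and 3 replaced). NBS in THF/H2O at 0 °C gives the terminal bromohydrin F9, K2CO3 in MeOH gives the terminal epoxide F10, and HIO4 in THF/Et2O gives the trisnor aldehyde F11. Wittig reaction of F11 with 2-(triphenylphosphoranylidene)propanal (toluene, 80 °C) gives the (E)-enal 4.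

**Further compounds**

F1 | step 13 | dimethyl acetal of aldehyde 16 | C=C/C=C(C)/CC/C=C(C)/CC[C@H](CC(OC)OC)/C(C)=C/CC=C(C)C
F2 | step 13 | alkylborane (9-BBN on C14) from F1 | B1(C2CCCC1CCC2)CC/C=C(C)/CC/C=C(C)/CC[C@H](CC(OC)OC)/C(C)=C/CC=C(C)C
F3 | step 13 | primary C14 alcohol | OCC/C=C(C)/CC/C=C(C)/CC[C@H](CC(OC)OC)/C(C)=C/CC=C(C)C
F4 | step 13 | primary C14 iodide | ICC/C=C(C)/CC/C=C(C)/CC[C@H](CC(OC)OC)/C(C)=C/CC=C(C)C
F5 | step 13 | α-alkylated trimethyl phosphonoacetate (acetal) | COC(=O)C(CC/C=C(C)/CC/C=C(C)/CC[C@H](CC(OC)OC)/C(C)=C/CC=C(C)C)P(=O)(OC)OC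
F6 | step 13 | phosphonate aldehyde | COC(=O)C(CC/C=C(C)/CC/C=C(C)/CC[C@H](CC=O)/C(C)=C/CC=C(C)C)P(=O)(OC)OC
F7 | step 4 | β-hydroxy sulfone | CC(C)(C)[Si](C)(C)OC/C=C(C)/CC/C=C(C)/CC/C=C(C)/C(O)C(C=C(C)C)S(=O)(=O)c1ccccc1
F8 | step 4 | β-keto sulfone | CC(C)(C)[Si](C)(C)OC/C=C(C)/CC/C=C(C)/CC/C=C(C)/C(=O)C(C=C(C)C)S(=O)(=O)c1ccccc1
F9 | step 2 | terminal bromohydrin | CC(C)(C)[Si](C)(C)OC/C=C(C)/CC/C=C(C)/CCC(Br)C(C)(C)O
F10 | step 2 | terminal epoxide | CC(C)(C)[Si](C)(C)OC/C=C(C)/CC/C=C(C)/CCC1OC1(C)C
F11 | step 2 | trisnor aldehyde | CC(C)(C)[Si](C)(C)OC/C=C(C)/CC/C=C(C)/CCC=O
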